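## Analysis of the target

Target **20** is (2S)-2-methyl-2-[(3E)-4-methyl-6-(2,6,6-trimethylcyclohex-1-en-1-yl)hex-3-en-1-yl]-2H-chromen-6-ol. Numbering follows the 2H-chromene (O1, C2, C3, C4, C4a, C5–C8, C8a), with the side chain counted C1'–C6' from C2. Ring A is the benzene ring with a free hydroxyl at C6, para to O1. Ring B is the pyran with the styrenyl C3=C4 double bond. The side chain carries an E-trisubstituted C3'=C4' alkene and ends in the tetrasubstituted cyclohexene ring C.

The only stereocentre is C2, a fully substituted carbon bonded to O1, C3, a methyl group and C1'H2. Its configuration is S (O1 > C3 > C1' > CH3), and there is no second stereocentre from which it could be relayed.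

Three features are sensitive:
- the hydroquinone-type phenol oxidises in air;
- the chromene can open by a light- or heat-driven 6π electrocyclic reaction to an achiral ortho-quinone methide, which would erode the configuration at C2;
- the side chain is a 1,5-diene that cyclises under Brønsted or Lewis acid.

The difficulty is to create an isolated, oxygen-bearing quaternary centre whose two saturated carbon substituents differ only from their second atom onwards. Every later step must also avoid ionisation at C4, cleavage of O1–C2 and enolate-driven opening of ring B.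

The strategy rests on one observation. At the chroman-4-one oxidation level, the C2 methyl group and one hydrogen on C3 can be traced to a single CH2 bridging C2 and C3 of a flat 2-alkylchromone. The stereocentre thereby becomes a choice between the two faces of the C2=C3–C4=O enone, and the C4 oxygen later serves as the handle for the C3=C4 alkene.

## Retrosynthetic reasoning

**20 ⇒ 19.** The O–Si bond at C6 is cut last. The phenol has to be masked through amide bases, an ylide, a one-electron reductant and a hydride. A triisopropylsilyl ether survives all of these and is removed by fluoride without acid, which the diene chain would not tolerate.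

**19 ⇒ 18 ⇒ 17.** The C3=C4 double bond is traced back to a C4 ketone through the C4 alcohol. Dehydration of **18** can only go towards C3, because C4a is aromatic. The forward elimination must not pass through a free C4 cation, which the C3'=C4' alkene could capture, so a neutral syn-elimination is planned. The configuration at C4 of **18** is irrelevant.

**17 ⇒ 16.** The C2 methyl group and one C3 hydrogen of **17** are joined in thought into the C1 bridge of cyclopropane **16**; in the forward sense the C7a–C1 bond is broken. This replaces the enantioselective installation of a methyl group at an oxygenated quaternary carbon by the cyclopropanation of an enone. The forward step has to cleave the external bond and not the ring-fusion bond C1a–C7a. One-electron reduction of the aryl ketone is chosen because the ketyl π system overlaps with the external bond, and the ring strain pays for the scission.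

**16 ⇒ 13 + 14 (key disconnection).** Both bonds to the bridge carbon, C1a–C1 and C7a–C1, are cut, which leads to chromone **13** and a one-carbon ylide source **14**. The cut is made here because **13** is planar and achiral, so only an enantioface has to be chosen, and the cis ring fusion follows from geometry. The forward reaction must achieve face-selective conjugate addition of ylide **15** to a fully substituted, oxygen-bearing β-carbon, followed by ring closure.

**13 ⇒ 4 + 11.** The C1'–C2' bond is cut. The methyl group of **4** is a vinylogous α-position and can be metalated to dienolate **12**; the allylic bromide **11** is a reactive SN2 partner that brings the E-alkene in ready-made. This is the most convergent cut and joins two fragments of similar size.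

**4 ⇒ 2 ⇒ 1.** Ring B of **4** is opened at O1–C2 and C2–C3, giving the ortho-hydroxyaryl methyl ketone **2** and a two-carbon acyl donor by way of diketone **3**. The two phenols of **1** are differentiated by silylation, because the 2'-hydroxyl is hydrogen-bonded to the ketone.

**11 ⇒ 10 ⇒ 7 ⇒ 5.** Bromide **11** comes from alcohol **10**. The E-trisubstituted alkene of **10** is traced to the terminal alkyne **7** by syn methylmetalation through alane **8** and aluminate **9**, with a one-carbon electrophile as trap. This fixes the geometry with certainty, which olefination of ketone **5** would not. Alkyne **7** comes from the methyl ketone **5** by elimination of its enol phosphate **6**.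

## Alternatives that were turned down

**Alternative 1: asymmetric ring-closing metathesis that differentiates two vinyl groups.**
- Disconnection: the C3=C4 bond, with C2 set at the same time.
- Forward key step: the aryl ether **A2**, which carries a styrenyl alkene and two enantiotopic vinyl groups on the carbinol carbon, would be closed by the enantiopure hexavalent molybdenum alkylidene **A3**, Mo(N-2,6-iPr2C6H3)(CHCMe2Ph)(3,3'-di-tert-butyl-5,5',6,6'-tetramethylbiphenyl-2,2'-diolate). The product is the 2-methyl-2-vinylchromene **A1**. Its vinyl group would then be hydroborated and coupled in a B-alkyl Suzuki reaction with alkenyl iodide **A4**, and the silyl ether removed.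
- For it: ring B, the C3=C4 alkene and the stereocentre are formed in one step. No C4 ketone ever exists, so no redox adjustment and no retro-oxa-Michael pathway arise. On the number of steps after the key step, and on how close the key step is to an established reaction class, this alternative is as strong as the chosen route or stronger.
- Against it: the weak point is **A2**. An aryl ether of a tertiary, doubly allylic carbinol cannot be made by SN2 or Mitsunobu chemistry, and metal-catalysed allylic etherification favours the linear dienyl ether. Once made, **A2** is set up for aromatic Claisen rearrangement and for ionisation to a pentadienyl cation. **A3** is also highly air- and moisture-sensitive and would have to distinguish groups around a centre whose other substituent is only a methyl group.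
- Comparison: the chosen strategy offers a key-step substrate, **13**, that is reached in six robust steps and is indefinitely stable, so the risk sits in one step only.

**Alternative 2: anodic dearomatising ketalisation at C8a.**
- Disconnection: the O1–C8a bond.
- Forward key step: constant-current oxidation of the 4-methoxyphenol **A6** at a graphite anode, in a nitrile solvent with a fluorinated alcohol, a hindered pyridine base and a perchlorate electrolyte. The phenoxonium ion would be captured at the methoxy-bearing carbon by the tertiary alcohol, held in place by the Z-alkene, to give the pyran-fused quinone monoketal **A5**. Reductive loss of methoxide would then restore the arene.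
- For it: the bonds at C2 are never touched, so a preformed carbinol configuration is carried through without risk. The oxidation is reagent-free and mild. On mildness this alternative is stronger than the chosen route, which uses amide bases and a one-electron reductant.
- Against it: the key step does not create the stereocentre. **A6** would need an enantioenriched tertiary alcohol in which methyl and a CH2 chain are told apart, so the central problem is moved and not solved. The tetrasubstituted ring C alkene and the C3'=C4' alkene are nucleophiles toward the phenoxonium ion and are themselves oxidisable. The rearomatisation of **A5** must cleave C8a–OMe and not C8a–O1, and the wrong choice returns **A6**. The Z-alkene needs a separate semi-reduction.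
- Comparison: the chosen strategy sets C2 catalytically on a substrate that has no competing π-nucleophile chemistry under the conditions of the key step.

**Alternative 3: one-carbon ring expansion of a benzofuranone.**
- Disconnection: C3–C4 and C4–C4a, by insertion of one carbon.
- Forward key step: the fully elaborated benzofuran-3(2H)-one **A8** would be treated with a C-silylated diazomethane under boron Lewis-acid activation. Migration of the aryl carbon would give the chroman-3-one **A7**, which is reduced and dehydrated; with C2 quaternary the alkene can only form towards C4.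
- For it: C2 is α to the carbonyl in **A8**, so the quaternary centre can be made by asymmetric enolate alkylation, a well-precedented way to such centres. A 3-ketone cannot open ring B by β-elimination, and even migration of C2 would lead to **17**, which converges on the same alkene. On precedent for the stereocentre and on the robustness of C2 afterwards this alternative is stronger.
- Against it: a Lewis acid strong enough to activate a hindered ketone flanked by a quaternary carbon is in the flask together with the acid-labile 1,5-diene chain. The product **A7** is a less hindered, easily enolised ketone that invites a second insertion and air oxidation. Asymmetric alkylation needs an activated electrophile, so the unactivated C1'–C2' chain would have to be built in several further steps after an allylation.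
- Comparison: the chosen strategy keeps Lewis acids away from the chain and attaches the complete chain in one convergent alkylation.

Key step: step 7

Assumption: the LaLi3(diolate)3 catalyst of step 7 is written with the (S)-configured ligand. The sense of induction on a chromone cannot be derived from acyclic enones, so the antipodal ligand is to be used if the first experiment shows delivery to the Si face of C2.

## Route

Step 1
Reactants: 1 2',5'-dihydroxyacetophenone
Product: 2 1-[2-hydroxy-5-(triisopropylsilyloxy)phenyl]ethan-1-one
Conditions: TIPSCl (1.05 equiv), imidazole, CH2Cl2/DMF, 0 °C → rt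
Reagents that add atoms: triisopropylsilyl chloride, CC(C)[Si](Cl)(C(C)C)C(C)C
Why: The 2'-hydroxyl is held in a hydrogen bond to the ketone and is flanked by the acyl group, so silylation should take place at the free 5'-hydroxyl only (selective phenol silylation).

Step 2
Reactants: 2 1-[2-hydroxy-5-(triisopropylsilyloxy)phenyl]ethan-1-one
Product: 4 2-methyl-6-(triisopropylsilyloxy)-4H-chromen-4-one, via aryl butane-1,3-dione 3 (not isolated)
Conditions: LiN(SiMe3)2 (3.3 equiv), THF, −78 °C; EtOAc, −78 °C → rt; aq. NH4Cl; crude 3, p-TsOH·H2O (10 mol%), toluene, 70 °C
Reagents that add atoms: ethyl acetate, CCOC(C)=O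
Why: Crossed Claisen condensation of the phenoxide–enolate dianion with the ester gives diketone 3, and deprotonation of 3 by the third equivalent of base drives the equilibrium. Acid then closes O1 onto the acetyl carbonyl and dehydrates to the pyranone (cyclodehydration of an ortho-hydroxyaryl 1,3-diketone); the aryl silyl ether tolerates both sets of conditions.

Step 3
Reactants: 5 dihydro-β-ionone, 4-(2,6,6-trimethylcyclohex-1-en-1-yl)butan-2-one
Product: 7 2-(but-3-yn-1-yl)-1,3,3-trimethylcyclohex-1-ene, via enol diethyl phosphate 6 (not isolated)
Conditions: LiN(iPr)2 (1.05 equiv), THF, −78 °C; ClP(O)(OEt)2, −78 °C → rt; LiN(iPr)2 (2.3 equiv), −78 °C → rt; H2O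
Reagents that add atoms: none
Why: Kinetic deprotonation at −78 °C takes place at the methyl group, the enolate is trapped on oxygen as enol phosphate 6, and excess amide base eliminates phosphate to the terminal alkyne, which is held as its acetylide and so protected from isomerisation (methyl ketone to terminal alkyne by enol phosphate elimination).

Step 4
Reactants: 7 2-(but-3-yn-1-yl)-1,3,3-trimethylcyclohex-1-ene
Product: 10 (2E)-3-methyl-5-(2,6,6-trimethylcyclohex-1-en-1-yl)pent-2-en-1-ol, via alkenyldimethylalane 8 (not isolated), via lithium alkenylaluminate 9 (not isolated)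
Conditions: Me3Al (2 equiv), Cp2ZrCl2 (20 mol%), CH2Cl2, 0 °C → rt; volatiles removed; n-BuLi, hexane/THF, −78 → 0 °C; (CH2O)n, rt; aq. work-up
Reagents that add atoms: trimethylaluminium, C[Al](C)C; paraformaldehyde (as formaldehyde), C=O
Why: Zirconium-catalysed carboalumination adds CH3 and Al syn across the alkyne with Al at the terminus, which fixes the E geometry of the future C3'=C4' bond. Conversion of 8 into aluminate 9 makes the alkenyl group nucleophilic enough to add to formaldehyde with retention (Negishi carboalumination with one-carbon trapping); the ring C alkene is inert.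

Step 5
Reactants: 10 (2E)-3-methyl-5-(2,6,6-trimethylcyclohex-1-en-1-yl)pent-2-en-1-ol
Product: 11 2-[(3E)-5-bromo-3-methylpent-3-en-1-yl]-1,3,3-trimethylcyclohex-1-ene
Conditions: PBr3 (0.4 equiv), Et2O, −10 → 0 °C; used crude
Reagents that add atoms: phosphorus tribromide, BrP(Br)Br
Why: Primary allylic alcohols of the geraniol type are converted by PBr3 in ether at low temperature into the primary bromides by SN2, without allylic transposition or loss of alkene geometry.

Step 6
Reactants: 4 2-methyl-6-(triisopropylsilyloxy)-4H-chromen-4-one; 11 2-[(3E)-5-bromo-3-methylpent-3-en-1-yl]-1,3,3-trimethylcyclohex-1-ene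
Product: 13 2-[(3E)-4-methyl-6-(2,6,6-trimethylcyclohex-1-en-1-yl)hex-3-en-1-yl]-6-(triisopropylsilyloxy)-4H-chromen-4-one, via lithium dienolate 12 (not isolated)
Conditions: LiN(iPr)2 (1.05 equiv), THF, −78 °C; then 11 (0.9 equiv), −78 → −40 °C
Reagents that add atoms: none
Why: The 2-methyl group of a chromone is a vinylogous α-position; LiN(iPr)2 gives the cross-conjugated dienolate 12, which alkylates at the exocyclic carbon because only that pathway restores the pyranone (lateral metalation and γ-alkylation of a 2-methylchromone). A primary allylic bromide is a fast SN2 partner at this temperature, and the slight excess of 4 limits double alkylation.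

Step 7
Reactants: 13 2-[(3E)-4-methyl-6-(2,6,6-trimethylcyclohex-1-en-1-yl)hex-3-en-1-yl]-6-(triisopropylsilyloxy)-4H-chromen-4-one; 14 trimethylsulfoxonium iodide
Product: 16 (1aR,7aS)-1a-[(3E)-4-methyl-6-(2,6,6-trimethylcyclohex-1-en-1-yl)hex-3-en-1-yl]-5-(triisopropylsilyloxy)-1a,7a-dihydrocyclopropa[b]chromen-7(1H)-one (cis-fused), via dimethylsulfoxonium methylide 15 (not isolated)
Conditions: 14, NaH, THF, 65 °C; filtered solution of 15 added over 3 h to 13, LaLi3[(S)-6,6'-(propane-1,3-diyldioxy)biphenyl-2,2'-diolate]3 (10 mol%), NaI (10 mol%), THF/toluene, −40 → −20 °C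
Reagents that add atoms: trimethylsulfoxonium iodide 14 (CH2 only), C[S+](C)(C)=O.[I-]
Why: Proposed new method: the oxophilic trivalent lanthanum centre of the LaLi3(diolate)3 complex is expected to bind the C4 carbonyl of the flat chromone 13 while a lithium aryloxide arm holds the sulfoxonium oxygen of ylide 15, so that the ylide carbon adds to C2 from one face (conjugate addition) and the C3 enolate then displaces the sulfoxide from the new CH2; the closest known reactions are the uncatalysed, racemic Corey–Chaykovsky cyclopropanation of chromones with this ylide and the LaLi3(biphenyldiolate)3/NaI-catalysed asymmetric cyclopropanation of acyclic aryl enones. The one ring formed, the cyclopropane, closes in a 3-exo-tet mode by intramolecular SN2 of the carbon terminus of the enolate on the sulfoxonium-bearing CH2. C1a, the future C2, is set by the catalyst, which has to deliver CH2 to the Re face of C2 (priority O1 > C3 > C1'); C7a is not an independent variable, since a three-membered ring can only be cis-fused to the pyranone. Attack at C2 and not at the carbonyl carbon is expected because addition of the stabilised sulfoxonium ylide to C=O is reversible whereas ring closure after 1,4-addition is not. The unactivated side-chain alkenes and the aryl silyl ether are inert to the ylide. Proton abstraction from C1' by the ylide only returns 13 and the sulfoxonium cation after reprotonation and is therefore not destructive. What is new is the acceptor, a fully substituted, oxygen-bearing β-carbon of a cyclic vinylogous ester that is less electrophilic than the acyclic enones on which this catalyst type is established, which is why carbonyl activation by lanthanum and slow addition of the ylide between −40 and −20 °C are specified.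

Step 8
Reactants: 16 the cis-fused (1aR,7aS)-cyclopropa[b]chromen-7-one of step 7
Product: 17 (2S)-2-methyl-2-[(3E)-4-methyl-6-(2,6,6-trimethylcyclohex-1-en-1-yl)hex-3-en-1-yl]-6-(triisopropylsilyloxy)-2,3-dihydro-4H-chromen-4-one
Conditions: SmI2 (2.5 equiv), t-BuOH (3 equiv), THF/DMPU, −78 → −20 °C
Reagents that add atoms: none
Why: Electron transfer from SmI2 to the aryl ketone gives a ketyl whose π orbital overlaps with the external C7a–C1 bond and is nearly orthogonal to the ring-fusion bond, so fragmentation releases the strain at the bridge carbon. A second electron and a proton from t-BuOH turn C1 into the C2 methyl group, and the trivalent samarium enolate is protonated at low temperature before it can expel the aryloxide (SmI2 reductive opening of an α-cyclopropyl ketone). No bond at C2 is broken, so its spatial arrangement is carried over and reads S in 17.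

Step 9
Reactants: 17 the (2S)-2,2-disubstituted 6-silyloxychroman-4-one of step 8
Product: 18 (2S,4RS)-2-methyl-2-[(3E)-4-methyl-6-(2,6,6-trimethylcyclohex-1-en-1-yl)hex-3-en-1-yl]-6-(triisopropylsilyloxy)-3,4-dihydro-2H-chromen-4-ol (both C4 epimers)
Conditions: NaBH4, CeCl3·7H2O, MeOH/THF, −20 → 0 °C
Reagents that add atoms: none
Why: Hydride reduction of the aryl ketone under Luche-type conditions is fast and nearly neutral, which avoids base-induced opening of ring B at O1–C2. The configuration at C4 is not controlled and does not matter, because C4 becomes sp2 in step 10.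

Step 10
Reactants: 18 the (2S,4RS)-chroman-4-ol of step 9
Product: 19 triisopropyl({(2S)-2-methyl-2-[(3E)-4-methyl-6-(2,6,6-trimethylcyclohex-1-en-1-yl)hex-3-en-1-yl]-2H-chromen-6-yl}oxy)silane
Conditions: Burgess reagent (MeO2CN–SO2NEt3 inner salt, 2 equiv), toluene, 50 °C, dark
Reagents that add atoms: none
Why: The Burgess reagent converts the secondary benzylic alcohol into a sulfamate that eliminates by a syn, intramolecular pathway under neutral conditions. C3 carries a hydrogen syn to the leaving group in either C4 epimer and C4a has none, so only the C3=C4 alkene can form (Burgess dehydration), and no free C4 cation is offered to the C3'=C4' alkene.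

Step 11
Reactants: 19 the (2S)-6-(triisopropylsilyloxy)-2H-chromene of step 10
Product: 20 (2S)-2-methyl-2-[(3E)-4-methyl-6-(2,6,6-trimethylcyclohex-1-en-1-yl)hex-3-en-1-yl]-2H-chromen-6-ol
Conditions: Bu4NF, AcOH (1:1), THF, 0 °C, argon, dark
Reagents that add atoms: none
Why: Fluoride cleaves the aryl O–Si bond selectively (fluoride desilylation). Buffering with AcOH keeps the electron-rich phenol protonated and limits air oxidation, and exclusion of light avoids electrocyclic opening of the chromene, which would erode the configuration at C2.

## Compound list

1 | 2',5'-dihydroxyacetophenone | CC(=O)c1cc(O)ccc1O | starting material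
2 | 1-[2-hydroxy-5-(triisopropylsilyloxy)phenyl]ethan-1-one | CC(=O)c1cc(O[Si](C(C)C)(C(C)C)C(C)C)ccc1O | intermediate
3 | 1-[2-hydroxy-5-(triisopropylsilyloxy)phenyl]butane-1,3-dione | CC(=O)CC(=O)c1cc(O[Si](C(C)C)(C(C)C)C(C)C)ccc1O | intermediate (not isolated)
4 | 2-methyl-6-(triisopropylsilyloxy)-4H-chromen-4-one | CC1=CC(=O)c2cc(O[Si](C(C)C)(C(C)C)C(C)C)ccc2O1 | intermediate
5 | dihydro-β-ionone, 4-(2,6,6-trimethylcyclohex-1-en-1-yl)butan-2-one | CC(=O)CCC1=C(C)CCCC1(C)C | starting material
6 | diethyl 4-(2,6,6-trimethylcyclohex-1-en-1-yl)but-1-en-2-yl phosphate | C=C(CCC1=C(C)CCCC1(C)C)OP(=O)(OCC)OCC | intermediate (not isolated)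
7 | 2-(but-3-yn-1-yl)-1,3,3-trimethylcyclohex-1-ene | C#CCCC1=C(C)CCCC1(C)C | intermediate
8 | dimethyl[(1E)-2-methyl-4-(2,6,6-trimethylcyclohex-1-en-1-yl)but-1-en-1-yl]alane | C[Al](C)/C=C(C)/CCC1=C(C)CCCC1(C)C | intermediate (not isolated)
9 | lithium butyl(dimethyl)[(1E)-2-methyl-4-(2,6,6-trimethylcyclohex-1-en-1-yl)but-1-en-1-yl]aluminate | [Li+].CCCC[Al-](C)(C)/C=C(C)/CCC1=C(C)CCCC1(C)C | intermediate (not isolated)
10 | (2E)-3-methyl-5-(2,6,6-trimethylcyclohex-1-en-1-yl)pent-2-en-1-ol | OC/C=C(C)/CCC1=C(C)CCCC1(C)C | intermediate
11 | 2-[(3E)-5-bromo-3-methylpent-3-en-1-yl]-1,3,3-trimethylcyclohex-1-ene | BrC/C=C(C)/CCC1=C(C)CCCC1(C)C | intermediate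
12 | lithium 2-methylidene-6-(triisopropylsilyloxy)-2H-chromen-4-olate | [Li+].C=C1C=C([O-])c2cc(O[Si](C(C)C)(C(C)C)C(C)C)ccc2O1 | intermediate (not isolated)
13 | 2-[(3E)-4-methyl-6-(2,6,6-trimethylcyclohex-1-en-1-yl)hex-3-en-1-yl]-6-(triisopropylsilyloxy)-4H-chromen-4-one | CC1=C(CC/C(C)=C/CCC2=CC(=O)c3cc(O[Si](C(C)C)(C(C)C)C(C)C)ccc3O2)C(C)(C)CCC1 | intermediate
14 | trimethylsulfoxonium iodide | C[S+](C)(C)=O.[I-] | starting material
15 | dimethylsulfoxonium methylide | [CH2-][S+](C)(C)=O | intermediate (not isolated)
16 | (1aR,7aS)-1a-[(3E)-4-methyl-6-(2,6,6-trimethylcyclohex-1-en-1-yl)hex-3-en-1-yl]-5-(triisopropylsilyloxy)-1a,7a-dihydrocyclopropa[b]chromen-7(1H)-one | CC1=C(CC/C(C)=C/CC[C@@]23C[C@@H]2C(=O)c2cc(O[Si](C(C)C)(C(C)C)C(C)C)ccc2O3)C(C)(C)CCC1 | intermediate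
17 | (2S)-2-methyl-2-[(3E)-4-methyl-6-(2,6,6-trimethylcyclohex-1-en-1-yl)hex-3-en-1-yl]-6-(triisopropylsilyloxy)-2,3-dihydro-4H-chromen-4-one | CC1=C(CC/C(C)=C/CC[C@@]2(C)CC(=O)c3cc(O[Si](C(C)C)(C(C)C)C(C)C)ccc3O2)C(C)(C)CCC1 | intermediate
18 | (2S,4RS)-2-methyl-2-[(3E)-4-methyl-6-(2,6,6-trimethylcyclohex-1-en-1-yl)hex-3-en-1-yl]-6-(triisopropylsilyloxy)-3,4-dihydro-2H-chromen-4-ol | CC1=C(CC/C(C)=C/CC[C@@]2(C)CC(O)c3cc(O[Si](C(C)C)(C(C)C)C(C)C)ccc3O2)C(C)(C)CCC1 | intermediate
19 | triisopropyl({(2S)-2-methyl-2-[(3E)-4-methyl-6-(2,6,6-trimethylcyclohex-1-en-1-yl)hex-3-en-1-yl]-2H-chromen-6-yl}oxy)silane | CC1=C(CC/C(C)=C/CC[C@@]2(C)C=Cc3cc(O[Si](C(C)C)(C(C)C)C(C)C)ccc3O2)C(C)(C)CCC1 | intermediate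
20 | (2S)-2-methyl-2-[(3E)-4-methyl-6-(2,6,6-trimethylcyclohex-1-en-1-yl)hex-3-en-1-yl]-2H-chromen-6-ol | CC1=C(CC/C(C)=C/CC[C@@]2(C)C=Cc3cc(O)ccc3O2)C(C)(C)CCC1 | target

## Step count and least certain steps

Total: 11 steps. Longest linear sequence: 9 steps (5 → 7 → 10 → 11 → 13 → 16 → 17 → 18 → 19 → 20, steps 3 to 11). The chromone branch (steps 1 and 2) joins at step 6.

**Step 7 (key step, the one step beyond known chemistry).**
- What may go wrong: poor facial selectivity, because the chiral pocket of the LaLi3(diolate)3 catalyst is shaped for acyclic enones. Slow or incomplete addition, because the fully substituted, oxygenated β-carbon is a weak acceptor. Expulsion of the aryloxide from the intermediate enolate (opening of ring B) before the three-membered ring closes.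
- Fallback: it sets out from 13 and comes back to the route at 16. Ylide 15, generated from 14 with NaH in dimethyl sulfoxide, reacts with 13 at room temperature without any catalyst. This is a known reaction of chromones and should give the racemic cis-fused cyclopropane F1. Preparative chromatography on a chiral stationary phase (cellulose tris(3,5-dimethylphenylcarbamate) on silica) then separates the (1aS,7aR) enantiomer F2, which is set aside, from the (1aR,7aS) enantiomer, which is 16.

**Step 8.**
- What may go wrong: scission of the ring-fusion bond instead of the external bond. This pathway is favoured electronically, because it would leave an oxygen-stabilised tertiary radical, and it leads to ring expansion. Further risks are over-reduction of the ketone, and expulsion of the aryloxide from the trivalent samarium enolate with loss of configuration at C2 on reclosure.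
- Fallback: it sets out from 16 and comes back at 17, replacing electron transfer by a two-electron opening. Sodium benzeneselenolate, made from (PhSe)2 and NaBH4 in EtOH/THF, attacks the unhindered bridge CH2 in an SN2 sense with the enolate as leaving group (homoconjugate addition). This gives the (2S)-2-[(phenylselanyl)methyl]chroman-4-one F3. Bu3SnH with AIBN in toluene at 80 °C, at high stannane concentration, then replaces selenium by hydrogen to give 17.

**Step 6.**
- What may go wrong: alkylation at C3 instead of C1', a second alkylation at C1', or conjugate addition of dienolate 12 to unreacted chromone. All of these follow from the ambident and basic character of the dienolate.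
- Fallback: it sets out from 11 and 2 and comes back at 13, forming the C1'–C2' bond on a simple ester and ring B last. The lithium enolate of ethyl acetate (LiN(iPr)2, THF, −78 °C) is alkylated with 11 to give ethyl (4E)-5-methyl-7-(2,6,6-trimethylcyclohex-1-en-1-yl)hept-4-enoate F4. Crossed Claisen condensation of the dianion of 2 (LiN(SiMe3)2, THF) with F4 gives the aryl 1,3-diketone F5. p-TsOH·H2O in toluene cyclodehydrates F5 to 13. Chromone 4 is then not needed.

**Step 10.**
- What may go wrong: ionisation of the sulfamate to a benzylic cation stabilised by O1, followed by capture by the C3'=C4' alkene or by the carbamate nitrogen instead of elimination.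
- Fallback: it sets out from 17, leaves out step 9 and comes back at 19. KN(SiMe3)2 in THF at −78 °C followed by PhNTf2 gives the (2S)-2H-chromen-4-yl trifluoromethanesulfonate F6; the kinetic enolate is kept cold so that it does not open ring B. Reduction catalysed by Pd(OAc)2/PPh3 with HCO2H and Et3N in DMF at 60 °C then replaces the triflate by hydrogen to give 19.

## Further compounds

F1 | step 7 | racemic cis-fused 1a-[(3E)-4-methyl-6-(2,6,6-trimethylcyclohex-1-en-1-yl)hex-3-en-1-yl]-5-(triisopropylsilyloxy)-1a,7a-dihydrocyclopropa[b]chromen-7(1H)-one | CC1=C(CC/C(C)=C/CCC23CC2C(=O)c2cc(O[Si](C(C)C)(C(C)C)C(C)C)ccc2O3)C(C)(C)CCC1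
F2 | step 7 | (1aS,7aR)-1a-[(3E)-4-methyl-6-(2,6,6-trimethylcyclohex-1-en-1-yl)hex-3-en-1-yl]-5-(triisopropylsilyloxy)-1a,7a-dihydrocyclopropa[b]chromen-7(1H)-one | CC1=C(CC/C(C)=C/CC[C@]23C[C@H]2C(=O)c2cc(O[Si](C(C)C)(C(C)C)C(C)C)ccc2O3)C(C)(C)CCC1
F3 | step 8 | (2S)-2-[(3E)-4-methyl-6-(2,6,6-trimethylcyclohex-1-en-1-yl)hex-3-en-1-yl]-2-[(phenylselanyl)methyl]-6-(triisopropylsilyloxy)-2,3-dihydro-4H-chromen-4-one | CC1=C(CC/C(C)=C/CC[C@@]2(C[Se]c3ccccc3)CC(=O)c3cc(O[Si](C(C)C)(C(C)C)C(C)C)ccc3O2)C(C)(C)CCC1
F4 | step 6 | ethyl (4E)-5-methyl-7-(2,6,6-trimethylcyclohex-1-en-1-yl)hept-4-enoate | CCOC(=O)CC/C=C(C)/CCC1=C(C)CCCC1(C)C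
F5 | step 6 | (6E)-1-[2-hydroxy-5-(triisopropylsilyloxy)phenyl]-7-methyl-9-(2,6,6-trimethylcyclohex-1-en-1-yl)non-6-ene-1,3-dione | CC1=C(CC/C(C)=C/CCC(=O)CC(=O)c2cc(O[Si](C(C)C)(C(C)C)C(C)C)ccc2O)C(C)(C)CCC1
F6 | step 10 | (2S)-2-methyl-2-[(3E)-4-methyl-6-(2,6,6-trimethylcyclohex-1-en-1-yl)hex-3-en-1-yl]-6-(triisopropylsilyloxy)-2H-chromen-4-yl trifluoromethanesulfonate | CC1=C(CC/C(C)=C/CC[C@@]2(C)C=C(OS(=O)(=O)C(F)(F)F)c3cc(O[Si](C(C)C)(C(C)C)C(C)C)ccc3O2)C(C)(C)CCC1
A1 | alternative 1 | (2S)-6-(tert-butyldimethylsilyloxy)-2-methyl-2-vinyl-2H-chromene | C=C[C@@]1(C)C=Cc2cc(O[Si](C)(C)C(C)(C)C)ccc2O1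
A2 | alternative 1 | tert-butyldimethyl{4-[(3-methylpenta-1,4-dien-3-yl)oxy]-3-vinylphenoxy}silane | C=CC(C)(C=C)Oc1ccc(O[Si](C)(C)C(C)(C)C)cc1C=C
A3 | alternative 1 | Mo(N-2,6-iPr2C6H3)(CHCMe2Ph)(3,3'-di-tert-butyl-5,5',6,6'-tetramethylbiphenyl-2,2'-diolate), one enantiomer of the biaryl axis | CC(C)c1cccc(C(C)C)c1N=[Mo]1(=CC(C)(C)c2ccccc2)Oc2c(C(C)(C)C)cc(C)c(C)c2-c2c(C)c(C)cc(C(C)(C)C)c2O1
A4 | alternative 1 | 2-[(3E)-4-iodo-3-methylbut-3-en-1-yl]-1,3,3-trimethylcyclohex-1-ene | CC1=C(CC/C(C)=C/I)C(C)(C)CCC1
A5 | alternative 2 | (2S)-8a-methoxy-2-methyl-2-[(3E)-4-methyl-6-(2,6,6-trimethylcyclohex-1-en-1-yl)hex-3-en-1-yl]-2H-chromen-6(8aH)-one, one C8a epimer drawn | CC1=C(CC/C(C)=C/CC[C@@]2(C)C=CC3=CC(=O)C=C[C@@]3(OC)O2)C(C)(C)CCC1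
A6 | alternative 2 | 3-[(1Z,3S,6E)-3-hydroxy-3,7-dimethyl-9-(2,6,6-trimethylcyclohex-1-en-1-yl)nona-1,6-dien-1-yl]-4-methoxyphenol | CC1=C(CC/C(C)=C/CC[C@](C)(O)/C=C\c2cc(O)ccc2OC)C(C)(C)CCC1
A7 | alternative 3 | (2S)-2-methyl-2-[(3E)-4-methyl-6-(2,6,6-trimethylcyclohex-1-en-1-yl)hex-3-en-1-yl]-6-(triisopropylsilyloxy)-2H-chromen-3(4H)-one | CC1=C(CC/C(C)=C/CC[C@@]2(C)C(=O)Cc3cc(O[Si](C(C)C)(C(C)C)C(C)C)ccc3O2)C(C)(C)CCC1
A8 | alternative 3 | (2S)-2-methyl-2-[(3E)-4-methyl-6-(2,6,6-trimethylcyclohex-1-en-1-yl)hex-3-en-1-yl]-5-(triisopropylsilyloxy)-1-benzofuran-3(2H)-one | CC1=C(CC/C(C)=C/CC[C@@]2(C)C(=O)c3cc(O[Si](C(C)C)(C(C)C)C(C)C)ccc3O2)C(C)(C)CCC1
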